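**Plan**
1. Retrosynthesis: the coumarin lactone ring is cut at C3–C4 and O1–C2 (Knoevenagel condensation/lactonisation) into salicylaldehyde 11 and pyranone acetic ester 23; the dihydropyranone ring is cut at C3–C4 and O1–C6 in one stroke into the β-oxido carbanion 18 and the alkynyl N-methoxy-N-methyl amide 15; the aryl–CH bond of the side chain is cut into an aryl Grignard reagent and a trans-epoxide.
2. Enabling feature: in the 2,3-dihydro-4H-pyran-4-one ring the ketone carbon C4 and the enol-ether carbon C6 are the carbonyl and β-carbons of an ynone (a 1,3-dielectrophile), and O1–C2H(CH3)–C3H2 is a 1,3-O,C-dinucleophile whose stereocenter lies between the two reacting atoms and is not touched.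
3. Helpers: the N-methoxy-N-methyl amide activates pyranone C4 and is expelled; the C6 arm is carried as a silyloxyethyl group (an ester would not survive the organolithium) and is oxidised to the acetic ester afterwards.
4. Forward order: arene with side chain and formyl group (steps 1–6); dihydropyranone ring (steps 7–10); coumarin lactone ring last (step 11); desilylation (step 12).
5. Stereochemistry: both side-chain centres come from (2R,3R)-2,3-dimethyloxirane by SN2 opening; pyranone C2 (S) comes from (S)-1-chloropropan-2-ol.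

Key step: step 8

Remark: compounds 1, 5, 12, 13 and 16 are taken as purchasable; by the CIP rules the side chain of the target is (2R,3R) and the pyranone centre is (S).

Step 1
Reactants: 1 1,3-bis(benzyloxy)-5-bromobenzene
Product: 3 2,4-bis(benzyloxy)-6-bromobenzaldehyde, via iminium chloride 2 (not isolated)
Conditions: POCl3, DMF, 0 → 80 °C; then aq NaOAc
Reagents that add atoms: N,N-dimethylformamide, CN(C)C=O; water, O
Why: Vilsmeier–Haack formylation, in which the chloroiminium electrophile should attack the position ortho to bromine and para to one benzyloxy group (the most activated ortho/para site) and the iminium salt is hydrolysed on work-up.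

Step 2
Reactants: 3 2,4-bis(benzyloxy)-6-bromobenzaldehyde
Product: 4 1,5-bis(benzyloxy)-3-bromo-2-methylbenzene
Conditions: Et3SiH, TFA, CH2Cl2, 0 °C → rt
Reagents that add atoms: none
Why: Ionic hydrogenation, in which the 2,4-dialkoxy-stabilised benzylic cation is reduced twice by the silane to the methyl group while the aryl bromide and the benzyl ethers should be inert at this temperature.

Step 3
Reactants: 4 1,5-bis(benzyloxy)-3-bromo-2-methylbenzene; 5 (2R,3R)-2,3-dimethyloxirane
Product: 7 (2R,3R)-3-[3,5-bis(benzyloxy)-2-methylphenyl]butan-2-ol, via arylmagnesium bromide 6 (not isolated)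
Conditions: Mg, THF, 50 °C; then CuI (10 mol %), 5, −30 °C → rt; aq NH4Cl
Reagents that add atoms: none
Why: Copper-catalysed Grignard opening of an epoxide (SN2, anti), in which the aryl group should enter with inversion at the attacked carbon and retention at the carbinol carbon, and because 5 is C2-symmetric either carbon gives the same (2R,3R) alcohol, which sets both side-chain stereocenters.

Step 4
Reactants: 7 (2R,3R)-3-[3,5-bis(benzyloxy)-2-methylphenyl]butan-2-ol
Product: 8 tert-butyl{[(2R,3R)-3-[3,5-bis(benzyloxy)-2-methylphenyl]butan-2-yl]oxy}dimethylsilane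
Conditions: TBSOTf, 2,6-lutidine, CH2Cl2, 0 °C
Reagents that add atoms: tert-butyldimethylsilyl triflate, CC(C)(C)[Si](C)(C)OS(=O)(=O)C(F)(F)F
Why: Silylation of the hindered secondary alcohol with the silyl triflate, needed so that the later aldehyde cannot close to a lactol with this hydroxyl.

Step 5
Reactants: 8 tert-butyl{[(2R,3R)-3-[3,5-bis(benzyloxy)-2-methylphenyl]butan-2-yl]oxy}dimethylsilane
Product: 10 2,4-bis(benzyloxy)-6-{(2R,3R)-3-[(tert-butyldimethylsilyl)oxy]butan-2-yl}-5-methylbenzaldehyde, via iminium chloride 9 (not isolated)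
Conditions: POCl3, DMF, 0 → 50 °C; then aq NaOAc
Reagents that add atoms: N,N-dimethylformamide, CN(C)C=O; water, O
Why: Vilsmeier–Haack formylation at the only free position that is para to a benzyloxy group (between the side chain and the other benzyloxy group), which should be preferred electronically over the position flanked by two benzyloxy groups, with a buffered work-up that spares the silyl ether.

Step 6
Reactants: 10 2,4-bis(benzyloxy)-6-{(2R,3R)-3-[(tert-butyldimethylsilyl)oxy]butan-2-yl}-5-methylbenzaldehyde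
Product: 11 6-{(2R,3R)-3-[(tert-butyldimethylsilyl)oxy]butan-2-yl}-2,4-dihydroxy-5-methylbenzaldehyde
Conditions: H2 (1 atm), Pd/C (10 %), EtOAc, rt
Reagents that add atoms: none
Why: Hydrogenolysis of both aryl benzyl ethers in neutral ethyl acetate, where the hindered, hydrogen-bonded aldehyde and the silyl ether should survive and no stereocenter is touched.

Step 7
Reactants: 12 tert-butyl(but-3-yn-1-yloxy)dimethylsilane; 13 N-methoxy-N-methylcarbamoyl chloride
Product: 15 5-[(tert-butyldimethylsilyl)oxy]-N-methoxy-N-methylpent-2-ynamide, via lithium acetylide 14 (not isolated)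
Conditions: n-BuLi, THF, −78 °C; then 13, −78 → 0 °C
Reagents that add atoms: none
Why: Acylation of a lithium acetylide by a carbamoyl chloride, which should stop at the alkynyl N-methoxy-N-methyl amide because the product is far less electrophilic than the chloride.

Step 8
Reactants: 16 (S)-1-chloropropan-2-ol; 15 5-[(tert-butyldimethylsilyl)oxy]-N-methoxy-N-methylpent-2-ynamide
Product: 20 (S)-6-{2-[(tert-butyldimethylsilyl)oxy]ethyl}-2-methyl-2,3-dihydro-4H-pyran-4-one, via lithium chloroalkoxide 17 (not isolated), via dilithium oxidoalkyl species 18 (not isolated), via hydroxy ynone 19 (not isolated)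
Conditions: 16, n-BuLi (1 equiv), THF, −78 °C; lithium naphthalenide (LiC10H8, 2 equiv), −78 °C; add 15, −78 °C; AcOH, −78 °C → rt; then TsOH·H2O (10 mol %), CH2Cl2, rt
Reagents that add atoms: none
Why: n-BuLi converts 16 into alkoxide 17, lithium naphthalenide cleaves its C–Cl bond reductively to the β-oxido alkyllithium 18 (β-elimination is slow at −78 °C because the leaving group would be lithium oxide), the carbanion adds 1,2 to the amide of 15 to give a lithium-chelated tetrahedral adduct that collapses only on the acidic quench to hydroxy ynone 19, and TsOH then lets the C2 hydroxyl add to the β-carbon of the ynone. The closest known reaction types are the Weinreb ketone synthesis with alkynyl N-methoxy-N-methyl amides (organolithium to ynone) and the acid-catalysed cyclisation of β-hydroxy ynones to 2,3-dihydro-4H-pyran-4-ones. The dihydropyranone ring closes by a 6-endo-dig oxa-Michael addition. No new stereocenter is formed: C2 of the ring is the carbinol carbon of 16, none of its bonds is broken, and because C3 carries no acidifying group there is no enolisation or retro-oxa-Michael path that could racemise it. The step needs 1,2- over 1,4-addition and addition over γ-deprotonation of 15, which the hard primary alkyllithium at −78 °C and the chelating amide (no second addition) should secure, and 6-endo over 5-exo closure, which the polarisation of the ynone toward its β-carbon secures.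

Step 9
Reactants: 20 (S)-6-{2-[(tert-butyldimethylsilyl)oxy]ethyl}-2-methyl-2,3-dihydro-4H-pyran-4-one
Product: 22 2-[(2S)-2-methyl-4-oxo-3,4-dihydro-2H-pyran-6-yl]acetic acid, via primary alcohol 21 (not isolated)
Conditions: Jones reagent (CrO3, H2SO4, H2O), acetone, 0 °C
Reagents that add atoms: water, O
Why: Jones oxidation, in which the acidic medium should cleave the primary silyl ether and hexavalent chromium oxidises the alcohol through the aldehyde hydrate to the acid, the vinylogous ester being stable to brief cold aqueous acid.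

Step 10
Reactants: 22 2-[(2S)-2-methyl-4-oxo-3,4-dihydro-2H-pyran-6-yl]acetic acid
Product: 23 methyl 2-[(2S)-2-methyl-4-oxo-3,4-dihydro-2H-pyran-6-yl]acetate
Conditions: TMSCHN2, PhMe/MeOH, 0 °C
Reagents that add atoms: (trimethylsilyl)diazomethane, C[Si](C)(C)C=[N+]=[N-]
Why: Diazoalkane esterification under neutral, cold conditions, which avoids heating the decarboxylation-prone vinylogous β-keto acid.

Step 11
Reactants: 11 6-{(2R,3R)-3-[(tert-butyldimethylsilyl)oxy]butan-2-yl}-2,4-dihydroxy-5-methylbenzaldehyde; 23 methyl 2-[(2S)-2-methyl-4-oxo-3,4-dihydro-2H-pyran-6-yl]acetate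
Product: 25 5-{(2R,3R)-3-[(tert-butyldimethylsilyl)oxy]butan-2-yl}-7-hydroxy-6-methyl-3-[(2S)-2-methyl-4-oxo-3,4-dihydro-2H-pyran-6-yl]-2H-chromen-2-one, via Knoevenagel alkylidene ester 24 (not isolated)
Conditions: piperidine (20 mol %), AcOH (20 mol %), toluene, 4 Å MS, 80 °C
Reagents that add atoms: none
Why: Knoevenagel condensation followed by lactonisation, in which the methylene of 23 (acidified by the ester and the vinylogous ketone) condenses with the aldehyde and the ortho hydroxyl closes the coumarin ring with loss of methanol, no stereocenter being involved.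

Step 12
Reactants: 25 5-{(2R,3R)-3-[(tert-butyldimethylsilyl)oxy]butan-2-yl}-7-hydroxy-6-methyl-3-[(2S)-2-methyl-4-oxo-3,4-dihydro-2H-pyran-6-yl]-2H-chromen-2-one
Product: 26 7-hydroxy-5-[(2R,3R)-3-hydroxybutan-2-yl]-6-methyl-3-[(2S)-2-methyl-4-oxo-3,4-dihydro-2H-pyran-6-yl]-2H-chromen-2-one
Conditions: HF·pyridine, THF, 0 °C → rt
Reagents that add atoms: none
Why: Fluoride-mediated cleavage of the secondary silyl ether under mildly acidic conditions that should leave the lactone, the enone and the three stereocenters untouched.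

**Compound list**
1 | 1,3-bis(benzyloxy)-5-bromobenzene | Brc1cc(OCc2ccccc2)cc(OCc2ccccc2)c1 | starting material
2 | N-[2,4-bis(benzyloxy)-6-bromobenzylidene]-N-methylmethanaminium chloride | C[N+](C)=Cc1c(Br)cc(OCc2ccccc2)cc1OCc1ccccc1.[Cl-] | intermediate
3 | 2,4-bis(benzyloxy)-6-bromobenzaldehyde | O=Cc1c(Br)cc(OCc2ccccc2)cc1OCc1ccccc1 | intermediate
4 | 1,5-bis(benzyloxy)-3-bromo-2-methylbenzene | Cc1c(Br)cc(OCc2ccccc2)cc1OCc1ccccc1 | intermediate
5 | (2R,3R)-2,3-dimethyloxirane | C[C@H]1O[C@@H]1C | starting material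
6 | [3,5-bis(benzyloxy)-2-methylphenyl]magnesium bromide | Cc1c([Mg]Br)cc(OCc2ccccc2)cc1OCc1ccccc1 | intermediate
7 | (2R,3R)-3-[3,5-bis(benzyloxy)-2-methylphenyl]butan-2-ol | Cc1c(OCc2ccccc2)cc(OCc2ccccc2)cc1[C@@H](C)[C@@H](C)O | intermediate
8 | tert-butyl{[(2R,3R)-3-[3,5-bis(benzyloxy)-2-methylphenyl]butan-2-yl]oxy}dimethylsilane | Cc1c(OCc2ccccc2)cc(OCc2ccccc2)cc1[C@@H](C)[C@@H](C)O[Si](C)(C)C(C)(C)C | intermediate
9 | N-(2,4-bis(benzyloxy)-6-{(2R,3R)-3-[(tert-butyldimethylsilyl)oxy]butan-2-yl}-5-methylbenzylidene)-N-methylmethanaminium chloride | Cc1c(OCc2ccccc2)cc(OCc2ccccc2)c(C=[N+](C)C)c1[C@@H](C)[C@@H](C)O[Si](C)(C)C(C)(C)C.[Cl-] | intermediate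
10 | 2,4-bis(benzyloxy)-6-{(2R,3R)-3-[(tert-butyldimethylsilyl)oxy]butan-2-yl}-5-methylbenzaldehyde | Cc1c(OCc2ccccc2)cc(OCc2ccccc2)c(C=O)c1[C@@H](C)[C@@H](C)O[Si](C)(C)C(C)(C)C | intermediate
11 | 6-{(2R,3R)-3-[(tert-butyldimethylsilyl)oxy]butan-2-yl}-2,4-dihydroxy-5-methylbenzaldehyde | Cc1c(O)cc(O)c(C=O)c1[C@@H](C)[C@@H](C)O[Si](C)(C)C(C)(C)C | intermediate
12 | tert-butyl(but-3-yn-1-yloxy)dimethylsilane | C#CCCO[Si](C)(C)C(C)(C)C | starting material
13 | N-methoxy-N-methylcarbamoyl chloride | CON(C)C(Cl)=O | starting material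
14 | {4-[(tert-butyldimethylsilyl)oxy]but-1-yn-1-yl}lithium | [Li]C#CCCO[Si](C)(C)C(C)(C)C | intermediate
15 | 5-[(tert-butyldimethylsilyl)oxy]-N-methoxy-N-methylpent-2-ynamide | CON(C)C(=O)C#CCCO[Si](C)(C)C(C)(C)C | intermediate
16 | (S)-1-chloropropan-2-ol | ClC[C@H](C)O | starting material
17 | lithium (S)-1-chloropropan-2-olate | ClC[C@H](C)O[Li] | intermediate
18 | (S)-[2-(lithiooxy)propyl]lithium | [Li]C[C@H](C)O[Li] | intermediate
19 | (S)-8-[(tert-butyldimethylsilyl)oxy]-2-hydroxyoct-5-yn-4-one | C[C@H](O)CC(=O)C#CCCO[Si](C)(C)C(C)(C)C | intermediate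
20 | (S)-6-{2-[(tert-butyldimethylsilyl)oxy]ethyl}-2-methyl-2,3-dihydro-4H-pyran-4-one | CC(C)(C)[Si](C)(C)OCCC1=CC(=O)C[C@H](C)O1 | intermediate
21 | (S)-6-(2-hydroxyethyl)-2-methyl-2,3-dihydro-4H-pyran-4-one | OCCC1=CC(=O)C[C@H](C)O1 | intermediate
22 | 2-[(2S)-2-methyl-4-oxo-3,4-dihydro-2H-pyran-6-yl]acetic acid | OC(=O)CC1=CC(=O)C[C@H](C)O1 | intermediate
23 | methyl 2-[(2S)-2-methyl-4-oxo-3,4-dihydro-2H-pyran-6-yl]acetate | COC(=O)CC1=CC(=O)C[C@H](C)O1 | intermediate
24 | methyl 3-(2-{(2R,3R)-3-[(tert-butyldimethylsilyl)oxy]butan-2-yl}-4,6-dihydroxy-3-methylphenyl)-2-[(2S)-2-methyl-4-oxo-3,4-dihydro-2H-pyran-6-yl]acrylate | COC(=O)C(=Cc1c(O)cc(O)c(C)c1[C@@H](C)[C@@H](C)O[Si](C)(C)C(C)(C)C)C1=CC(=O)C[C@H](C)O1 | intermediate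
25 | 5-{(2R,3R)-3-[(tert-butyldimethylsilyl)oxy]butan-2-yl}-7-hydroxy-6-methyl-3-[(2S)-2-methyl-4-oxo-3,4-dihydro-2H-pyran-6-yl]-2H-chromen-2-one | Cc1c(O)cc2oc(=O)c(C3=CC(=O)C[C@H](C)O3)cc2c1[C@@H](C)[C@@H](C)O[Si](C)(C)C(C)(C)C | intermediate
26 | 7-hydroxy-5-[(2R,3R)-3-hydroxybutan-2-yl]-6-methyl-3-[(2S)-2-methyl-4-oxo-3,4-dihydro-2H-pyran-6-yl]-2H-chromen-2-one | Cc1c(O)cc2oc(=O)c(C3=CC(=O)C[C@H](C)O3)cc2c1[C@@H](C)[C@@H](C)O | target

**Totals**
Total step count: 12. Longest linear sequence: 8 steps (steps 1–6, 11, 12).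

**Steps most likely to fail**

Step 8 (key step). What may go wrong: β-elimination of the β-oxido alkyllithium before it is acylated, electron transfer from residual lithium naphthalenide to the ynamide, and γ-deprotonation or 1,4-addition in place of 1,2-addition. The fallback sets out from 12 and comes back at 20, and makes the ynone by joining pyranone C4 to C5 instead. Commercial ethyl (S)-3-hydroxybutanoate is converted with MeNHOMe·HCl and i-PrMgCl into (S)-3-hydroxy-N-methoxy-N-methylbutanamide F1, which is silylated (TESCl, imidazole) to (S)-N-methoxy-N-methyl-3-[(triethylsilyl)oxy]butanamide F2. Lithium acetylide 14 (from 12 and n-BuLi) adds to F2 to give (S)-8-[(tert-butyldimethylsilyl)oxy]-2-[(triethylsilyl)oxy]oct-5-yn-4-one F3. Aqueous AcOH/THF removes the triethylsilyl group selectively to give 19, and catalytic TsOH·H2O closes it to 20.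

Step 11. What may go wrong: slow condensation at the doubly ortho-substituted aldehyde, addition of piperidine to the enol-ether carbon of the pyranone with ring opening, and Michael addition of a second molecule of 23 to coumarin C4. The fallback sets out from 11 and 22 and comes back at 26, and makes the condensation intramolecular. The 4-hydroxyl of 11 (the 2-hydroxyl is hydrogen-bonded to the aldehyde) is silylated with TBSCl and imidazole to give 4-[(tert-butyldimethylsilyl)oxy]-6-{(2R,3R)-3-[(tert-butyldimethylsilyl)oxy]butan-2-yl}-2-hydroxy-5-methylbenzaldehyde F4. Esterification of F4 with acid 22 (EDC·HCl, DMAP, CH2Cl2) gives 5-[(tert-butyldimethylsilyl)oxy]-3-{(2R,3R)-3-[(tert-butyldimethylsilyl)oxy]butan-2-yl}-2-formyl-4-methylphenyl 2-[(2S)-2-methyl-4-oxo-3,4-dihydro-2H-pyran-6-yl]acetate F5. Its methylene, now flanked by an aryl ester, closes on the neighbouring aldehyde with Et3N to give 7-[(tert-butyldimethylsilyl)oxy]-5-{(2R,3R)-3-[(tert-butyldimethylsilyl)oxy]butan-2-yl}-6-methyl-3-[(2S)-2-methyl-4-oxo-3,4-dihydro-2H-pyran-6-yl]-2H-chromen-2-one F6. HF·pyridine removes both silyl groups to give 26.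

Step 5. What may go wrong: attack of the bulky iminium electrophile at the position between the two benzyloxy groups or no attack at all next to the branched side chain, and partial loss of the silyl ether. The fallback sets out from 8 and comes back at 10, and reverses the polarity at the arene carbon. NBS in MeCN (small electrophile, para to a benzyloxy group) gives 1,5-bis(benzyloxy)-2-bromo-3-{(2R,3R)-3-[(tert-butyldimethylsilyl)oxy]butan-2-yl}-4-methylbenzene F7. Bromine–lithium exchange with t-BuLi (THF, −78 °C) gives (2,4-bis(benzyloxy)-6-{(2R,3R)-3-[(tert-butyldimethylsilyl)oxy]butan-2-yl}-5-methylphenyl)lithium F8, which is formylated with DMF to give 10.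

**Further compounds**
F1 | step 8 | (S)-3-hydroxy-N-methoxy-N-methylbutanamide | C[C@H](O)CC(=O)N(C)OC
F2 | step 8 | (S)-N-methoxy-N-methyl-3-[(triethylsilyl)oxy]butanamide | C[C@H](O[Si](CC)(CC)CC)CC(=O)N(C)OC
F3 | step 8 | (S)-8-[(tert-butyldimethylsilyl)oxy]-2-[(triethylsilyl)oxy]oct-5-yn-4-one | C[C@H](O[Si](CC)(CC)CC)CC(=O)C#CCCO[Si](C)(C)C(C)(C)C
F4 | step 11 | 4-[(tert-butyldimethylsilyl)oxy]-6-{(2R,3R)-3-[(tert-butyldimethylsilyl)oxy]butan-2-yl}-2-hydroxy-5-methylbenzaldehyde | Cc1c(O[Si](C)(C)C(C)(C)C)cc(O)c(C=O)c1[C@@H](C)[C@@H](C)O[Si](C)(C)C(C)(C)C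
F5 | step 11 | 5-[(tert-butyldimethylsilyl)oxy]-3-{(2R,3R)-3-[(tert-butyldimethylsilyl)oxy]butan-2-yl}-2-formyl-4-methylphenyl 2-[(2S)-2-methyl-4-oxo-3,4-dihydro-2H-pyran-6-yl]acetate | Cc1c(O[Si](C)(C)C(C)(C)C)cc(OC(=O)CC2=CC(=O)C[C@H](C)O2)c(C=O)c1[C@@H](C)[C@@H](C)O[Si](C)(C)C(C)(C)C
F6 | step 11 | 7-[(tert-butyldimethylsilyl)oxy]-5-{(2R,3R)-3-[(tert-butyldimethylsilyl)oxy]butan-2-yl}-6-methyl-3-[(2S)-2-methyl-4-oxo-3,4-dihydro-2H-pyran-6-yl]-2H-chromen-2-one | Cc1c(O[Si](C)(C)C(C)(C)C)cc2oc(=O)c(C3=CC(=O)C[C@H](C)O3)cc2c1[C@@H](C)[C@@H](C)O[Si](C)(C)C(C)(C)C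
F7 | step 5 | 1,5-bis(benzyloxy)-2-bromo-3-{(2R,3R)-3-[(tert-butyldimethylsilyl)oxy]butan-2-yl}-4-methylbenzene | Cc1c(OCc2ccccc2)cc(OCc2ccccc2)c(Br)c1[C@@H](C)[C@@H](C)O[Si](C)(C)C(C)(C)C
F8 | step 5 | (2,4-bis(benzyloxy)-6-{(2R,3R)-3-[(tert-butyldimethylsilyl)oxy]butan-2-yl}-5-methylphenyl)lithium | Cc1c(OCc2ccccc2)cc(OCc2ccccc2)c([Li])c1[C@@H](C)[C@@H](C)O[Si](C)(C)C(C)(C)C
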